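The earlier runs and the new flask are simulated on assumed constants; scatter was added.

The partner is the reagent to follow in this flask, where a single-handed catalyst turns a racemic substrate into left-handed and right-handed product.

common to all: left-handed substrate 0.017 M; right-handed substrate 0.017 M; partner 0.0425 M; added ligand 1.2 mM
- beta: precatalyst 3.8 mM; run made earlier
- flask: precatalyst 1.9 mM; time 3.0 d

beta run (percent of the left-handed substrate and right-handed substrate together charged)

| time / h | left-handed product / % | right-handed product / % | left-handed substrate / % |
|---|---|---|---|
| 2.50 | 0.5 | 0.1 | 48.3 |
| 8.00 | 7.6 | 0.7 | 44.0 |
| 15.0 | 14.7 | 0.7 | 39.4 |
| 20.0 | 18.8 | 0.5 | 38.5 |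

(readings scatter by 0.3 percentage points)

- catalyst is single-handed; left-handed substrate and right-handed substrate are mirror images of each other, charged as a racemate, each of them at the stated concentration
- the earlier runs were read with a standard deviation of 0.3 percentage points
- an excess is the difference of the two amounts in percent of their sum
- an excess is below zero if the other one leads
- no earlier run changes the charge of precatalyst; that part of a forecast is a guess

* excess of left-handed product over right-handed product in the product at 4.0 h
* excess of left-handed product over right-handed product in the product at 3.0 d
* part of the left-handed substrate and right-handed substrate charged together that has reacted at 3.0 d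

By charge the two substrates together are the limiting reagent, since the flask holds 1.25 equivalents of partner. The balance then reads: conversion equals those equivalents times the partner share, the part of the charged partner that ends in product.

The excess rests on a small reading: in beta, right-handed product stands far below left-handed product. In beta it reads 90.9 % at 15.0 h and 94.8 % at 20.0 h, and that spread measures how far the scatter of 0.3 percentage points carries. Conversion moves in proportion to the share, so the share is the number to know. The charge of precatalyst is the weak point: no earlier run changes it.

Beta's last reading gives a share of 15.4 %. Scaling it by the precatalyst charge, as a guess, gives the flask 7.72 %, hence 9.65 % conversion. This reckoning holds that figure as a low mark, because beta was still forming product at its last reading, and it expects an excess near the beta readings at both times.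

The forecast puts the excess at 88 % and 90 %, and its conversion of 27 % stands above that low mark, on the ground “Taking half the rate over 70 h gives about 31% conversion”, then lowered to allow for decay and titration. The flask gives 98.1 %, 98.1 % and 9.92 %.

    precatalyst → catalyst (k = 0.0480 h⁻¹)
    partner + catalyst + left-handed substrate → catalyst + left-handed product (k = 5000 M⁻² h⁻¹)
    left-handed substrate ⇌ right-handed substrate (k = 0.0920 h⁻¹)
    partner + catalyst + right-handed substrate → catalyst + right-handed product (k = 47.0 M⁻² h⁻¹)
    partner → decomposed reagent (k = 0.120 h⁻¹)
    catalyst + added ligand ⇌ idle complex (K = 5000 M⁻¹, k = 7500 M⁻¹ h⁻¹)

At 3.00 d the flask holds 0 % of its partner and 90 % of its left-handed substrate, with 0.0391 M of decomposed reagent, so the partner ran out first. The balance gives the flask a share of 7.94 %, half of beta's reading. The neighbouring flask with [partner] at 0.017 M has 0.500 equivalents, so the same share reckons to 3.97 % conversion, and that neighbour gives 4.09 %.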